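The chromone is cut at the C4a–C5 bond. Its benzene ring (C4a, C5, C6, C7, C8, C8a), oxygenated at C5, C7 and C8a and carrying the acyl carbon C4 on C4a, is the signature of a Claisen-folded polyketide chain, and that is the feature exploited. One intramolecular Claisen condensation closes this ring as a triol from open-chain methyl 3,5-dioxo-6-(3-tridecylisoxazol-5-yl)hexanoate. In that precursor C4, C3 and C2 with the tridecyl chain are stored as a 3,5-disubstituted isoxazole, a latent 1,3-dicarbonyl unit that offers no partner for aldol closures; N–O hydrogenolysis and acid afterwards unveil the enaminone and close the pyranone ring.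

Key step: step 5

Assumption: diene 9 (the bis-silyl dienol ether of methyl acetoacetate) is taken as a purchasable reagent, and oxime 2 is used as its E/Z mixture, since the C=N geometry disappears in the nitrile oxide.

Step 1
Reactants: 1 tetradecanal
Product: 2 tetradecanal oxime
Conditions: NH2OH·HCl, NaOAc, EtOH/H2O, 25 °C
Reagents that add atoms: hydroxylamine hydrochloride, Cl.NO
Why: Oxime formation by condensation of an unhindered aliphatic aldehyde with hydroxylamine under acetate buffering should be fast and clean.

Step 2
Reactants: 2 tetradecanal oxime, 3 propyne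
Product: 6 5-methyl-3-tridecylisoxazole, via N-hydroxytetradecanimidoyl chloride 4 (not isolated), via tetradecanenitrile oxide 5 (not isolated)
Conditions: NCS, DMF, 25 °C; then propyne (5 equiv, 1 M in THF), Et3N (slow addition), 0 → 25 °C, sealed vessel
Reagents that add atoms: none
Why: Chlorination of the aldoxime and dehydrochlorination release the nitrile oxide, whose Huisgen 1,3-dipolar cycloaddition with a terminal alkyne should place the alkyne substituent at C5, while slow base addition and excess propyne hold back furoxan dimerisation.

Step 3
Reactants: 6 5-methyl-3-tridecylisoxazole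
Product: 8 2-(3-tridecylisoxazol-5-yl)acetic acid, via (3-tridecylisoxazol-5-yl)methyllithium 7 (not isolated)
Conditions: n-BuLi, THF, −78 °C; then excess CO2 (inverse addition), −78 → 0 °C; 1 M HCl
Reagents that add atoms: carbon dioxide, O=C=O
Why: Lateral lithiation of a 3-alkyl-5-methylisoxazole should occur at the more acidic, primary C5 methyl group rather than at the C3 alpha-methylene, and carboxylation of the organolithium by inverse quench onto excess CO2 gives the heteroarylacetic acid.

Step 4
Reactants: 8 2-(3-tridecylisoxazol-5-yl)acetic acid, 9 1-methoxy-1,3-bis(trimethylsilyloxy)buta-1,3-diene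
Product: 11 methyl 3,5-dioxo-6-(3-tridecylisoxazol-5-yl)hexanoate, via 2-(3-tridecylisoxazol-5-yl)acetyl chloride 10 (not isolated)
Conditions: (COCl)2, cat. DMF, CH2Cl2, 0 → 25 °C, evaporate; then 9 (1.5 equiv), CH2Cl2, −78 → 20 °C; 1 M HCl, 0 °C
Reagents that add atoms: none
Why: The acid chloride undergoes a Mukaiyama-type C-acylation at the terminal carbon of the bis-silyl dienol ether, a neutral equivalent of the acetoacetate dianion, so the strongly CH-acidic isoxazolylacetyl donor never meets a strong base that could enolise it or turn it into a ketene, and the acidic work-up cleaves the remaining silyl enol ether to the tricarbonyl ester.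

Step 5
Reactants: 11 methyl 3,5-dioxo-6-(3-tridecylisoxazol-5-yl)hexanoate
Product: 12 2-(3-tridecylisoxazol-5-yl)benzene-1,3,5-triol
Conditions: NaOMe (6 equiv), degassed MeOH, 25 → 65 °C, Ar; then 1 M HCl, 0 °C
Reagents that add atoms: none
Why: Excess methoxide deprotonates 11 reversibly at its methylene groups; the carbanion at hexanoate C6 (future C4a), stabilised by the C5 ketone and the electron-poor isoxazol-5-yl ring, adds to the ester carbonyl C1 (future C5), methoxide leaves, and the cyclohexane-1,3,5-trione enolises to the aromatic triol, held as its phenoxide. The closest known reaction is the intramolecular Claisen (Dieckmann-type) condensation by which open-chain 3,5,7-trioxo esters fold to acylphloroglucinols. The benzene ring closes in the 6-(enolexo)-exo-trig mode, and no stereocentre is created. Two selectivities are needed: Claisen rather than aldol folding, and C- rather than O-acylation of the enolate. The first is secured by the isoxazole, which keeps the future C4 and C2 non-electrophilic and the future C3 non-nucleophilic, so that C6 to C1 is the only carbon–carbon pairing able to give a six-membered ring. The second is secured by excess methoxide, in which the C6 carbanion of the polyanion should be a better nucleophile than the delocalised diketonate oxygen, ester exchange is degenerate for the methyl ester, and aromatisation makes only the C–C closure irreversible.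

Step 6
Reactants: 12 2-(3-tridecylisoxazol-5-yl)benzene-1,3,5-triol
Product: 14 5,7-dihydroxy-2-tridecyl-4H-chromen-4-one, via (Z)-3-amino-1-(2,4,6-trihydroxyphenyl)hexadec-2-en-1-one 13 (not isolated)
Conditions: H2 (1 atm), Pd/C, EtOH, 25 °C; filter; then aq. HCl, 80 °C
Reagents that add atoms: none
Why: Hydrogenolysis of the weak isoxazole N–O bond should give the hydrogen-bonded Z beta-enaminone, a vinylogous amide that resists further reduction, and in aqueous acid either of the two equivalent ortho hydroxyls adds to the amino-bearing carbon and ammonia is expelled (conjugate addition–elimination, the chromone cyclisation of an o-hydroxyaryl enaminone), any hydrolysis to the 1,3-diketone leading to the same chromone.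

Compound list
1 | tetradecanal | CCCCCCCCCCCCCC=O | starting material
2 | tetradecanal oxime (E/Z mixture) | CCCCCCCCCCCCCC=NO | intermediate
3 | propyne | CC#C | starting material
4 | N-hydroxytetradecanimidoyl chloride | CCCCCCCCCCCCCC(Cl)=NO | intermediate
5 | tetradecanenitrile oxide | CCCCCCCCCCCCCC#[N+][O-] | intermediate
6 | 5-methyl-3-tridecylisoxazole | CCCCCCCCCCCCCc1cc(C)on1 | intermediate
7 | (3-tridecylisoxazol-5-yl)methyllithium | [Li]Cc1cc(CCCCCCCCCCCCC)no1 | intermediate
8 | 2-(3-tridecylisoxazol-5-yl)acetic acid | CCCCCCCCCCCCCc1cc(CC(=O)O)on1 | intermediate
9 | 1-methoxy-1,3-bis(trimethylsilyloxy)buta-1,3-diene (C1=C2 geometry immaterial) | COC(O[Si](C)(C)C)=CC(=C)O[Si](C)(C)C | starting material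
10 | 2-(3-tridecylisoxazol-5-yl)acetyl chloride | CCCCCCCCCCCCCc1cc(CC(=O)Cl)on1 | intermediate
11 | methyl 3,5-dioxo-6-(3-tridecylisoxazol-5-yl)hexanoate | CCCCCCCCCCCCCc1cc(CC(=O)CC(=O)CC(=O)OC)on1 | intermediate
12 | 2-(3-tridecylisoxazol-5-yl)benzene-1,3,5-triol | CCCCCCCCCCCCCc1cc(-c2c(O)cc(O)cc2O)on1 | intermediate
13 | (Z)-3-amino-1-(2,4,6-trihydroxyphenyl)hexadec-2-en-1-one | CCCCCCCCCCCCC/C(N)=C/C(=O)c1c(O)cc(O)cc1O | intermediate
14 | 5,7-dihydroxy-2-tridecyl-4H-chromen-4-one | CCCCCCCCCCCCCc1cc(=O)c2c(O)cc(O)cc2o1 | target

Total step count: 6. Longest linear sequence: 6 steps (1 to 14).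

Steps most likely to fail

1. Step 5 (key step). The enolate may acylate on oxygen, lactonising the chain to a 4-hydroxypyran-2-one instead of closing the carbocycle. Methoxide may also cleave the 1,3-diketone by retro-Claisen attack, and the electron-rich phenoxide may oxidise if air enters. The fallback buys the benzene ring instead of folding it; it sets out from oxime 2 and comes back at 12. 2,4,6-Trimethoxybenzaldehyde is homologated with dimethyl (1-diazo-2-oxopropyl)phosphonate (K2CO3, MeOH; Ohira–Bestmann reaction) to 2-ethynyl-1,3,5-trimethoxybenzene F1. Nitrile oxide 5, generated from 2 through 4 as in step 2, is cycloadded to this alkyne to give 3-tridecyl-5-(2,4,6-trimethoxyphenyl)isoxazole F2. BBr3 (CH2Cl2, −78 → 25 °C) then cleaves the three methyl ethers and delivers 12, which continues through step 6.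

2. Step 4. The diene may be acylated at its central carbon or on oxygen instead of the terminal carbon, liberated HCl may protodesilylate it before it reacts, and the tricarbonyl ester may lactonise during work-up or chromatography. The fallback replaces the neutral silyl nucleophile by the classical dianion acylation; it sets out from acid 8 and comes back at 11. Acid 8 is activated with 1,1'-carbonyldiimidazole (THF, 25 °C) to 1-(1H-imidazol-1-yl)-2-(3-tridecylisoxazol-5-yl)ethan-1-one F3. This is added at −78 °C to an excess of the dianion of methyl acetoacetate (NaH, then n-BuLi, THF, 0 °C), and the gamma-carbon Claisen acylation should give 11 after an acidic quench.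

3. Step 3. Metalation may compete at the C3 alpha-methylene or at ring C4, the product carboxylate may quench unreacted organolithium by proton transfer, and the heteroarylacetic acid may lose CO2 on warming. The fallback brings in the acetic acid carbons with the dipolarophile instead of by carboxylation; it sets out from oxime 2 and comes back at 8, so it also replaces step 2. Nitrile oxide 5 (from 2 through 4, NCS then Et3N) is cycloadded to but-3-yn-1-ol to give 2-(3-tridecylisoxazol-5-yl)ethan-1-ol F4. Oxidation of this primary alcohol with catalytic TEMPO and PhI(OAc)2 in MeCN/H2O should then give acid 8.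

Further compounds
F1 | step 5 | 2-ethynyl-1,3,5-trimethoxybenzene | C#Cc1c(OC)cc(OC)cc1OC
F2 | step 5 | 3-tridecyl-5-(2,4,6-trimethoxyphenyl)isoxazole | CCCCCCCCCCCCCc1cc(-c2c(OC)cc(OC)cc2OC)on1
F3 | step 4 | 1-(1H-imidazol-1-yl)-2-(3-tridecylisoxazol-5-yl)ethan-1-one | CCCCCCCCCCCCCc1cc(CC(=O)n2ccnc2)on1
F4 | step 3 | 2-(3-tridecylisoxazol-5-yl)ethan-1-ol | CCCCCCCCCCCCCc1cc(CCO)on1
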